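**Retrosynthetic overview**

- The strategy rests on the lactone O1–C2(=O)–C3–C4–C5 with exocyclic C6 (bearing ring A, 3-hydroxy-4,5-dimethoxyphenyl) and C7 (CH2 bearing ring B, 4-hydroxy-3-methoxyphenyl). The chain O1–C5–C4–C7–ring B is a 3-arylpropyl ester, and its middle CH2 (C4) lies 1,5 to C3.
- The C3=C6 benzylidene is traced back to a C6 ketone (reduction, mesylation, E1cB), so ring A enters as an aroyl group on C3 and no condensation on the finished lactone is needed.
- The C3–C4 bond and the lactone, the only ring built, come from enantioselective C–H insertion of a rhodium carbene at C3 of a 3-arylpropyl 2-diazo-3-aryl-3-oxopropanoate.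
- The diazo keto ester comes from diazo transfer onto the β-keto ester, which is assembled from the ring A aroyl Meldrum's acid and the ring B propanol.
- Both phenols are carried as tert-butyldimethylsilyl (TBS) ethers from the start and are freed in the last step.

Key step: step 7

Assumption: the enantiomer of Rh2(PTTL)4 (dirhodium tetrakis[N-phthaloyl-tert-leucinate]) is chosen by a trial run to deliver the 4R lactone. Compounds 1 and 4 are taken as purchasable.

Step 1
Reactants: 1 4-(3-hydroxypropyl)-2-methoxyphenol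
Product: 2 tert-butyl{4-[3-(TBS-oxy)propyl]-2-methoxyphenoxy}dimethylsilane (bis-TBS ether of 1)
Conditions: TBSCl (2.4 equiv), imidazole (5 equiv), DMF, 0 °C to rt
Reagents that add atoms: tert-butyldimethylsilyl chloride, CC(C)(C)[Si](C)(C)Cl
Why: Imidazole-promoted silylation converts the phenol and the primary alcohol together into TBS ethers, which is more dependable than trying to silylate the phenol alone.

Step 2
Reactants: 2 bis-TBS ether of 1
Product: 3 3-[4-(TBS-oxy)-3-methoxyphenyl]propan-1-ol
Conditions: camphorsulfonic acid (10 mol %), MeOH/CH2Cl2 1:1, 0 °C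
Reagents that add atoms: none
Why: Acid-catalysed methanolysis removes a primary alkyl TBS ether much faster than an aryl TBS ether, whose oxygen is less basic, so the propanol should be freed while the phenol stays protected.

Step 3
Reactants: 4 3-hydroxy-4,5-dimethoxybenzoic acid
Product: 6 3-(TBS-oxy)-4,5-dimethoxybenzoic acid, via silyl ester 5 (not isolated)
Conditions: TBSCl (2.5 equiv), imidazole (5 equiv), DMF, rt; extractive work-up, then AcOH/THF/H2O 3:1:1, rt
Reagents that add atoms: tert-butyldimethylsilyl chloride, CC(C)(C)[Si](C)(C)Cl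
Why: Silylation gives the silyl ether and silyl ester together, and the far more labile silyl ester should be hydrolysed selectively by aqueous acetic acid, leaving the aryl TBS ether intact.

Step 4
Reactants: 6 3-(TBS-oxy)-4,5-dimethoxybenzoic acid; 7 Meldrum's acid (2,2-dimethyl-1,3-dioxane-4,6-dione)
Product: 8 5-{[3-(TBS-oxy)-4,5-dimethoxyphenyl](hydroxy)methylidene}-2,2-dimethyl-1,3-dioxane-4,6-dione (aroyl Meldrum's acid, enol form)
Conditions: DCC (1.2 equiv), DMAP (1.5 equiv), CH2Cl2, 0 °C to rt; filter, cold aq KHSO4 wash; used crude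
Reagents that add atoms: none
Why: Carbodiimide activation with DMAP transfers the aroyl group to C5 of Meldrum's acid (C-acylation), giving the enolised acyl Meldrum's acid that serves as a masked aroylketene.

Step 5
Reactants: 8 aroyl Meldrum's acid; 3 3-[4-(TBS-oxy)-3-methoxyphenyl]propan-1-ol
Product: 10 3-[4-(TBS-oxy)-3-methoxyphenyl]propyl 3-[3-(TBS-oxy)-4,5-dimethoxyphenyl]-3-oxopropanoate, via aroylketene 9 (not isolated)
Conditions: toluene, 100 °C (8 in slight excess)
Reagents that add atoms: none
Why: Thermolysis of the acyl Meldrum's acid expels acetone and CO2 to give an aroylketene, which the primary alcohol traps at the ketene carbon to form the β-keto ester (acyl Meldrum's acid alcoholysis).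

Step 6
Reactants: 10 β-keto ester
Product: 11 3-[4-(TBS-oxy)-3-methoxyphenyl]propyl 2-diazo-3-[3-(TBS-oxy)-4,5-dimethoxyphenyl]-3-oxopropanoate
Conditions: 4-acetamidobenzenesulfonyl azide (1.2 equiv), Et3N, MeCN, 0 °C to rt
Reagents that add atoms: 4-acetamidobenzenesulfonyl azide, CC(=O)Nc1ccc(cc1)S(=O)(=O)N=[N+]=[N-]
Why: Regitz diazo transfer from the sulfonyl azide to the doubly activated methylene of the β-keto ester under amine base installs the diazo group at C3.

Step 7
Reactants: 11 diazo keto ester
Product: 12 (4R)-3-[3-(TBS-oxy)-4,5-dimethoxybenzoyl]-4-[4-(TBS-oxy)-3-methoxybenzyl]dihydrofuran-2(3H)-one (C3 epimerisable, carried on as formed)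
Conditions: Rh2(PTTL)4 (2 mol %, the enantiomer that gives the 4R lactone), 4 Å molecular sieves, CH2Cl2, rt, slow addition of 11
Reagents that add atoms: none
Why: The divalent rhodium carboxylate expels N2 from 11 to give an electrophilic rhodium-bound carbene at C3, which inserts into a C4–H bond through a concerted, asynchronous three-centre transition state (H shifts to C3 as C3–C4 forms, with retention at C4) and releases the catalyst. The closest known reaction type is the dirhodium-catalysed 1,5-C–H insertion of alkyl 2-diazo-3-oxo esters, and of 3-arylpropyl diazoacetates, into the ester chain to give 4-benzyl γ-butyrolactones. The lactone closes in the five-membered (1,5) mode, C3 onto C4 across C2–O1–C5, after the ester rotates into its s-cis form. C4 is set by the chiral phthalimido-tert-leucinate ligand wall, which should let only one of the two enantiotopic C4 hydrogens reach the carbene; C3 settles by enolisation with aroyl trans to benzyl and is erased in step 9. The step needs 1,5-insertion to win over six-membered insertion at the benzylic C7–H, four-membered insertion at C5–H and attack on ring B; this is secured by the ring-size preference, the inductive deactivation of C5–H by O1, the seven-membered or larger closure that ring B would need, and an aroyl group that offers no reachable C–H bond.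

Step 8
Reactants: 12 (4R)-3-aroyl lactone
Product: 13 (4R)-3-{[3-(TBS-oxy)-4,5-dimethoxyphenyl](hydroxy)methyl}-4-[4-(TBS-oxy)-3-methoxybenzyl]dihydrofuran-2(3H)-one (mixture at C3 and the carbinol carbon)
Conditions: NaBH4 (1.5 equiv), THF/EtOH, −20 to 0 °C; aq NH4Cl
Reagents that add atoms: none
Why: Sodium borohydride reduces the aryl ketone of the β-keto lactone faster than the lactone carbonyl at low temperature; the carbinol centre and C3 are left uncontrolled because both are erased in the next step, and C4 is not touched.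

Step 9
Reactants: 13 hydroxy lactone
Product: 15 (3E,4R)-3-[3-(TBS-oxy)-4,5-dimethoxybenzylidene]-4-[4-(TBS-oxy)-3-methoxybenzyl]dihydrofuran-2(3H)-one, via mesylate 14 (not isolated)
Conditions: MsCl (1.5 equiv), Et3N (3 equiv), CH2Cl2, 0 °C; then DBU (2 equiv), 0 °C to rt
Reagents that add atoms: none
Why: Mesylation of the benzylic alcohol and E1cB elimination through the lactone enolate should give the conjugated benzylidene, both diastereomers converging on the E alkene (ring A trans to the lactone carbonyl), which is favoured in the enolate transition state and at equilibrium, while C4 stays intact as long as base excess and time are limited.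

Step 10
Reactants: 15 bis-TBS benzylidene lactone
Product: 16 (3E,4R)-3-(3-hydroxy-4,5-dimethoxybenzylidene)-4-(4-hydroxy-3-methoxybenzyl)dihydrofuran-2(3H)-one (CNP0187799.1)
Conditions: Bu4NF (2.5 equiv), AcOH (3 equiv), THF, 0 °C
Reagents that add atoms: none
Why: Fluoride cleaves the two aryl silicon–oxygen bonds, and the acetic acid buffer protonates the phenoxides at once so that the lactone, the enoate and the allylic C4 stereocentre are not exposed to base.

**Compound list**

1 | 4-(3-hydroxypropyl)-2-methoxyphenol | COc1cc(CCCO)ccc1O | starting material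
2 | tert-butyl{4-[3-(TBS-oxy)propyl]-2-methoxyphenoxy}dimethylsilane | COc1cc(CCCO[Si](C)(C)C(C)(C)C)ccc1O[Si](C)(C)C(C)(C)C | intermediate
3 | 3-[4-(TBS-oxy)-3-methoxyphenyl]propan-1-ol | COc1cc(CCCO)ccc1O[Si](C)(C)C(C)(C)C | intermediate
4 | 3-hydroxy-4,5-dimethoxybenzoic acid | COc1cc(C(=O)O)cc(O)c1OC | starting material
5 | tert-butyldimethylsilyl 3-(TBS-oxy)-4,5-dimethoxybenzoate | COc1cc(C(=O)O[Si](C)(C)C(C)(C)C)cc(O[Si](C)(C)C(C)(C)C)c1OC | intermediate (not isolated)
6 | 3-(TBS-oxy)-4,5-dimethoxybenzoic acid | COc1cc(C(=O)O)cc(O[Si](C)(C)C(C)(C)C)c1OC | intermediate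
7 | Meldrum's acid | CC1(C)OC(=O)CC(=O)O1 | starting material
8 | 5-{[3-(TBS-oxy)-4,5-dimethoxyphenyl](hydroxy)methylidene}-2,2-dimethyl-1,3-dioxane-4,6-dione | CC1(C)OC(=O)C(=C(O)c2cc(O[Si](C)(C)C(C)(C)C)c(OC)c(OC)c2)C(=O)O1 | intermediate
9 | 3-[3-(TBS-oxy)-4,5-dimethoxyphenyl]-3-oxoprop-1-en-1-one (aroylketene) | O=C=CC(=O)c1cc(O[Si](C)(C)C(C)(C)C)c(OC)c(OC)c1 | intermediate (not isolated)
10 | 3-[4-(TBS-oxy)-3-methoxyphenyl]propyl 3-[3-(TBS-oxy)-4,5-dimethoxyphenyl]-3-oxopropanoate | COc1cc(CCCOC(=O)CC(=O)c2cc(O[Si](C)(C)C(C)(C)C)c(OC)c(OC)c2)ccc1O[Si](C)(C)C(C)(C)C | intermediate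
11 | 3-[4-(TBS-oxy)-3-methoxyphenyl]propyl 2-diazo-3-[3-(TBS-oxy)-4,5-dimethoxyphenyl]-3-oxopropanoate | [N-]=[N+]=C(C(=O)OCCCc1ccc(O[Si](C)(C)C(C)(C)C)c(OC)c1)C(=O)c1cc(O[Si](C)(C)C(C)(C)C)c(OC)c(OC)c1 | intermediate (key-step precursor)
12 | (4R)-3-[3-(TBS-oxy)-4,5-dimethoxybenzoyl]-4-[4-(TBS-oxy)-3-methoxybenzyl]dihydrofuran-2(3H)-one | COc1cc(C[C@H]2COC(=O)C2C(=O)c2cc(O[Si](C)(C)C(C)(C)C)c(OC)c(OC)c2)ccc1O[Si](C)(C)C(C)(C)C | intermediate (key-step product)
13 | (4R)-3-{[3-(TBS-oxy)-4,5-dimethoxyphenyl](hydroxy)methyl}-4-[4-(TBS-oxy)-3-methoxybenzyl]dihydrofuran-2(3H)-one | COc1cc(C[C@H]2COC(=O)C2C(O)c2cc(O[Si](C)(C)C(C)(C)C)c(OC)c(OC)c2)ccc1O[Si](C)(C)C(C)(C)C | intermediate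
14 | methanesulfonate of 13 | COc1cc(C[C@H]2COC(=O)C2C(OS(C)(=O)=O)c2cc(O[Si](C)(C)C(C)(C)C)c(OC)c(OC)c2)ccc1O[Si](C)(C)C(C)(C)C | intermediate (not isolated)
15 | (3E,4R)-3-[3-(TBS-oxy)-4,5-dimethoxybenzylidene]-4-[4-(TBS-oxy)-3-methoxybenzyl]dihydrofuran-2(3H)-one | COc1cc(C[C@H]2COC(=O)/C2=C/c2cc(O[Si](C)(C)C(C)(C)C)c(OC)c(OC)c2)ccc1O[Si](C)(C)C(C)(C)C | intermediate
16 | (3E,4R)-3-(3-hydroxy-4,5-dimethoxybenzylidene)-4-(4-hydroxy-3-methoxybenzyl)dihydrofuran-2(3H)-one | COc1cc(C[C@H]2COC(=O)/C2=C/c2cc(O)c(OC)c(OC)c2)ccc1O | target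

**Step count**

Total steps: 10. Longest linear sequence: 8 (steps 1, 2, 5–10; equally 3–10).

**Steps most likely to fail**

Step 7. The highly electrophilic acyl-substituted carbene may discriminate poorly between the two enantiotopic C4 hydrogens. It may also leak into benzylic C7–H or C5–H insertion, carbene dimerisation or O–H insertion by adventitious water. The fallback sets out from alcohol 3 and comes back to the route at hydroxy lactone 13. It keeps the C3–C4 insertion but uses the established diazoacetate and carboxamidate-catalyst version, then adds ring A by aldol reaction.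
- Alcohol 3 is acylated with bromoacetyl bromide (NaHCO3, MeCN, 0 °C) to 3-[4-(TBS-oxy)-3-methoxyphenyl]propyl bromoacetate F1.
- N,N'-Ditosylhydrazine and DBU (THF, 0 °C) convert it into 3-[4-(TBS-oxy)-3-methoxyphenyl]propyl diazoacetate F2.
- Dirhodium tetrakis[methyl (4R)-2-oxo-1-(3-phenylpropanoyl)imidazolidine-4-carboxylate], Rh2(4R-MPPIM)4, or its 4S antipode if that is the one giving the R product, in refluxing CH2Cl2 should give (4R)-4-[4-(TBS-oxy)-3-methoxybenzyl]dihydrofuran-2(3H)-one F3.
- Purchased 3-hydroxy-4,5-dimethoxybenzaldehyde F4 is silylated (TBSCl, imidazole, DMF) to 3-(TBS-oxy)-4,5-dimethoxybenzaldehyde F5.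
- The lithium enolate of F3 (LiN(iPr)2, THF, −78 °C) should add to F5 anti to the C4 benzyl group to give 13.

Step 9. Geometric control may be lost in the E1cB step, the amidine base may pull the double bond into the ring through the dienolate (which would erase C4), or the aryl silyl ethers may be partly lost. The fallback sets out from keto lactone 12 and comes back at 15, bypassing steps 8 and 9.
- The sodium chelate of 12 (NaH, THF, 0 °C) is triflated with PhNTf2 to (3Z,4R)-3-{[3-(TBS-oxy)-4,5-dimethoxyphenyl][(trifluoromethanesulfonyl)oxy]methylidene}-4-[4-(TBS-oxy)-3-methoxybenzyl]dihydrofuran-2(3H)-one F6, with the triflate oxygen held cis to the lactone carbonyl by chelation.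
- Reduction with Pd(OAc)2, PPh3, HCO2H and Bu3N (DMF, 60 °C) should replace the triflate by hydrogen with retention, placing ring A trans to the carbonyl as in 15.

Step 4. Aroyl transfer from the electron-rich acid to Meldrum's acid may be slow, the O-acylisourea may rearrange to the N-acylurea, and the acyl Meldrum's acid may decompose on handling. The fallback sets out from alcohol 3, Meldrum's acid 7 and acid 6 and comes back at β-keto ester 10, bypassing steps 4 and 5 by a decarboxylative Claisen condensation.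
- Alcohol 3 and Meldrum's acid 7 in toluene at 100 °C should give the malonic half ester 3-{3-[4-(TBS-oxy)-3-methoxyphenyl]propoxy}-3-oxopropanoic acid F7.
- Acid 6 is activated with carbonyldiimidazole (THF, rt) as [3-(TBS-oxy)-4,5-dimethoxyphenyl](1H-imidazol-1-yl)methanone F8.
- The magnesium salt of F7 (MgCl2, Et3N, THF) is acylated by F8, and acidic work-up with loss of CO2 should give 10.

**Further compounds**

F1 | step 7 | 3-[4-(TBS-oxy)-3-methoxyphenyl]propyl bromoacetate | COc1cc(CCCOC(=O)CBr)ccc1O[Si](C)(C)C(C)(C)C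
F2 | step 7 | 3-[4-(TBS-oxy)-3-methoxyphenyl]propyl diazoacetate | COc1cc(CCCOC(=O)C=[N+]=[N-])ccc1O[Si](C)(C)C(C)(C)C
F3 | step 7 | (4R)-4-[4-(TBS-oxy)-3-methoxybenzyl]dihydrofuran-2(3H)-one | COc1cc(C[C@H]2COC(=O)C2)ccc1O[Si](C)(C)C(C)(C)C
F4 | step 7 | 3-hydroxy-4,5-dimethoxybenzaldehyde (purchased) | COc1cc(C=O)cc(O)c1OC
F5 | step 7 | 3-(TBS-oxy)-4,5-dimethoxybenzaldehyde | COc1cc(C=O)cc(O[Si](C)(C)C(C)(C)C)c1OC
F6 | step 9 | (3Z,4R)-3-{[3-(TBS-oxy)-4,5-dimethoxyphenyl][(trifluoromethanesulfonyl)oxy]methylidene}-4-[4-(TBS-oxy)-3-methoxybenzyl]dihydrofuran-2(3H)-one | COc1cc(C[C@H]2COC(=O)/C2=C(\OS(=O)(=O)C(F)(F)F)c2cc(O[Si](C)(C)C(C)(C)C)c(OC)c(OC)c2)ccc1O[Si](C)(C)C(C)(C)C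
F7 | step 4 | 3-{3-[4-(TBS-oxy)-3-methoxyphenyl]propoxy}-3-oxopropanoic acid | COc1cc(CCCOC(=O)CC(=O)O)ccc1O[Si](C)(C)C(C)(C)C
F8 | step 4 | [3-(TBS-oxy)-4,5-dimethoxyphenyl](1H-imidazol-1-yl)methanone | COc1cc(C(=O)n2ccnc2)cc(O[Si](C)(C)C(C)(C)C)c1OC
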